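## The problem

(7'S,8'S)-Nocomtal (17) is a 1,4-benzodioxane neolignan. An enal-bearing arene (ring A: enal carbon C1, oxygens O3 and O4 on C3 and C4, methoxy on C5) is bridged through O3 and O4 by the two-carbon unit C7'–C8', which completes the dioxane ring B; C7' carries the guaiacyl ring C and C8' the hydroxymethyl arm C9'. The first task is constitutional: O3 must end on C7' and O4 on C8', because the opposite pairing gives a regioisomeric skeleton from the same pieces. The second is stereochemical: two adjacent centres must be trans and of the (7'S,8'S) series. The two centres differ in kind. C8' is an ordinary secondary ether carbon that must be set absolutely and can then direct its neighbour, whereas C7' is benzylic to a ring with a para oxygen, ionises readily, and so cannot be trusted under acid but can be corrected by it. The reagents are limited by the (E)-enal (reducible, Michael acceptor, best made late), the ring C phenol, the benzylic aryl ether C7'–O3 (hydrogenolysis, strong acid), and every intermediate in which C8' lies next to a carbonyl group (epimerisation, β-elimination of the C9' oxygen). The key step rests on the ionisable C7' together with a ring A phenol oxygen O3 held ortho to the O4 ether: capture of a C7' cation by O3 closes a six-membered ring whose trans form, with ring C and the C9' arm both equatorial, is the more stable.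

## Retrosynthesis

**17 from 16 (two O–Si bonds).** The ring C phenol and the C9' hydroxyl are released last from the bis-silyl ether 16 with buffered fluoride. Benzyl ethers were weighed against this. Their removal by hydrogenolysis would also threaten the benzylic C7'–O3 bond, an aryl dioxolane and the enal, so silyl ethers are preferred. This costs a change of chiral-pool source from an O-benzyl serine to a glycerate.

**16 from 15 (the C=C bond of the enal).** A two-carbon formylmethylene ylide converts the ring A aldehyde 15 into the (E)-enal. Making the enal late keeps it away from hydride, Grignard and acid steps. The forward reaction must stop after one homologation.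

**15 from 14 (aldehyde from dioxolane).** The ring A aldehyde is masked as the dioxolane in 14 because the preceding steps use a hydride and an aryl Grignard reagent. The unmasking directly follows the ring closure, so any acetal lost during that closure is already the product of this step.

**14 from 12 (cut of O3–C7', the key disconnection).** Opening ring B at the benzylic ether gives the phenol–alcohol 12. This cut is preferred to O4–C8' because C7' is the carbon that ionises easily. Closure at C7' is therefore reversible and self-correcting, and 12 may be a mixture of C7' epimers. Closure at C8' would be a one-off substitution that fixes whatever ratio it produces. The precursor has one defined stereocentre instead of two and no ring B. The forward reaction must ionise C7' with catalytic acid, trap the cation with O3, and let the cis isomer 13 revert until the trans isomer 14 dominates.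

**12 from 9 and 8 (cut of the C7'–aryl bond).** Since the C7' configuration is irrelevant, the alcohol is simply made by adding the aryl Grignard reagent 10 (from bromide 8) to the aldehyde 11. Aldehyde 11 is generated from the ester 9 by hydride and never isolated, because an α-aryloxy aldehyde epimerises easily. The free O3 phenol is carried through; it only consumes one extra equivalent of hydride.

**9 from 6, and 6 from 4 and 5 (acetal; cut of O4–C8').** The dioxolane 9 comes from aldehyde 6. The aryl ether 6 arises by displacement of the triflate 4 by 5-hydroxyvanillin (5) with inversion. This one step settles both the constitution and the absolute configuration. The hydroxyl para to the formyl group of 5 is the more acidic, so the monoanion alkylates at O4, and the (R) centre of 4 becomes the (S) centre that is C8'. The formyl group is thus used twice, first to direct the alkylation and later as the anchor of the enal.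

**4 from 3, 2 and 1; 8 from 7.** The triflate 4 comes from the hydroxy ester 3, made by selective primary silylation of methyl D-glycerate (2), itself released from the commercial acetonide 1. The bromide 8 is the silyl ether of 4-bromo-2-methoxyphenol (7).

## Roads not taken

**Alternative 1:** The cut is O4–C8', with C7' set first. A chiral iridium catalyst ([Ir(cod)Cl]2 with a phosphoramidite ligand) would make the branched (R)-allyl aryl ether A1 from O3 and a ring C cinnamyl unit. The key step then treats A1 with I2 and NaHCO3, so that the free O4 phenol attacks the internal alkene carbon in a 6-exo mode and gives the trans iodomethyl benzodioxane aldehyde A2.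
- Merits: enantiocontrol is catalytic, no stereocentre ever sits next to a carbonyl group, and the ring A aldehyde needs no protection. In these respects it is better than the chosen plan and probably shorter on paper.
- Weak points:
  - The iridium step must etherify O3 although O4 is the more acidic oxygen, so O4 has to be masked and unmasked.
  - A1 is both allylic and para-oxybenzylic, so it is prone to ionisation (loss of the C7' configuration) and to aromatic Claisen rearrangement.
  - The iodoetherification is irreversible, so the trans/cis ratio is a kinetic result with no means of correction.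
  - I2 can iodinate the electron-rich rings.
  - The iodide of A2, which sits next to an oxygen-bearing carbon, is slow to exchange for oxygen.
- Comparison: the chosen plan offers a cheap chiral-pool centre and a closure that repairs its own stereochemical errors.

**Alternative 2:** The cut removes C7'–C8' and C8'–O4 at once. The racemic benzodioxole acetal A3 would be opened at C7'–O4 by a confined chiral Brønsted acid, ethyl diazoacetate would add its carbon to C7', and the O4 phenol would displace N2, expanding the five-membered acetal to ring B and giving the trans diester A4.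
- Merits: this is the most convergent idea. A3 comes from two simple pieces in one condensation, and a single step would make two bonds and both stereocentres. If it worked it would need roughly half the steps of the chosen plan.
- Weak points:
  - The step has no close counterpart on this substrate class and needs three selectivities together: which C–O bond of the unsymmetrical acetal ionises (this decides the constitution), the face of the C7' cation within an ion pair, and trans over cis.
  - Aryl or hydride shifts in the diazonium intermediate compete with ring closure.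
  - A4 has two esters that must end at different oxidation levels, and its C8' is α to an ester.
- Comparison: against the better step economy, the chosen plan uses only known reaction types and relies on an equilibrium, not an undeveloped catalyst, for its stereochemistry.

**Alternative 3:** The cut is the aryl C–O bond O4–C4. Both stereocentres would be set in the open chain, and the bromo alcohol A5 would be closed with CuI, 3,4,7,8-tetramethyl-1,10-phenanthroline and Cs2CO3 to the trans benzodioxane methyl ester A6 with retention at both centres.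
- Merits: the ring closure touches no stereocentre. The ring A building block is symmetrical about its C1–C4 axis before O-methylation, so the O3/O4 question is solved by construction. No α-aryloxy carbonyl compound occurs. If the trans/cis equilibrium of the chosen plan were less one-sided than expected, this road would be the better one.
- Weak points:
  - The O3–C7' bond of A5 must be made with defined configuration at the very carbon that ionises, so any substitution there can leak through a cationic pathway.
  - The bromide is flanked by two ortho oxygen substituents and the nucleophile is a secondary alcohol, a demanding case for copper-mediated etherification at high temperature.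
  - The ester must be reduced and re-oxidised before the enal can be made.
  - The ring C benzyl ether has to be removed beside the C7'–O3 bond.
- Comparison: the chosen plan needs only one stereodefining operation (a single inversion), and its closing step accepts any C7' mixture.

Key step: step 8

Assumption: compounds 1, 5 and 7 and all reagents are taken as purchasable, and the trans-diequatorial 2-aryl-3-(oxymethyl)-1,4-benzodioxane is taken to be the more stable diastereomer, as in related neolignans.

## Route

Step 1
Reactants: 1 methyl (4R)-2,2-dimethyl-1,3-dioxolane-4-carboxylate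
Product: 2 methyl (2R)-2,3-dihydroxypropanoate (methyl D-glycerate)
Conditions: AcOH/H2O (4:1), 40 °C; toluene azeotrope
Reagents that add atoms: none
Why: Acid-catalysed hydrolysis of the isopropylidene acetal; no bond to the stereocentre is broken and the methyl ester survives dilute acetic acid.

Step 2
Reactants: 2 methyl (2R)-2,3-dihydroxypropanoate
Product: 3 methyl (2R)-3-[(tert-butyldiphenylsilyl)oxy]-2-hydroxypropanoate
Conditions: TBDPSCl (1.05 equiv), imidazole, CH2Cl2, 0 °C
Reagents that add atoms: tert-butyl(chloro)diphenylsilane, CC(C)(C)[Si](Cl)(c1ccccc1)c1ccccc1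
Why: Selective monosilylation of a 1,2-diol at the primary hydroxyl; the secondary hydroxyl next to the ester is hindered and less nucleophilic, and the bulky silyl chloride widens the difference.

Step 3
Reactants: 3 methyl (2R)-3-[(tert-butyldiphenylsilyl)oxy]-2-hydroxypropanoate
Product: 4 methyl (2R)-3-[(tert-butyldiphenylsilyl)oxy]-2-[(trifluoromethanesulfonyl)oxy]propanoate
Conditions: Tf2O, 2,6-lutidine, CH2Cl2, −78 °C; cold aqueous work-up, used at once
Reagents that add atoms: trifluoromethanesulfonic anhydride, O=S(=O)(OS(=O)(=O)C(F)(F)F)C(F)(F)F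
Why: O-Sulfonylation of an α-hydroxy ester with retention, since the C–O bond is not touched; the hindered base at low temperature avoids displacement and elimination.

Step 4
Reactants: 4 methyl (2R)-3-[(tert-butyldiphenylsilyl)oxy]-2-[(trifluoromethanesulfonyl)oxy]propanoate; 5 3,4-dihydroxy-5-methoxybenzaldehyde (5-hydroxyvanillin)
Product: 6 methyl (2S)-3-[(tert-butyldiphenylsilyl)oxy]-2-(4-formyl-2-hydroxy-6-methoxyphenoxy)propanoate
Conditions: 5 (1.2 equiv), K2CO3 (1.2 equiv), MeCN, 0 °C → rt
Reagents that add atoms: none
Why: SN2 displacement of an α-triflyloxy ester by a phenoxide (Williamson-type etherification) with inversion, which turns the (R) centre into the (S) centre that becomes C8'. One equivalent of carbonate places the charge on the hydroxyl para to the formyl group, the more acidic one, so the new bond is O4–C8'; the low temperature limits lactonisation onto the free O3 hydroxyl and β-elimination.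

Step 5
Reactants: 7 4-bromo-2-methoxyphenol
Product: 8 (4-bromo-2-methoxyphenoxy)tri(propan-2-yl)silane
Conditions: TIPSCl, imidazole, DMF, rt
Reagents that add atoms: chlorotri(propan-2-yl)silane, CC(C)[Si](Cl)(C(C)C)C(C)C
Why: Imidazole-mediated silylation of a phenol; the triisopropylsilyl ether tolerates Grignard formation and the later acid steps and still lets the para oxygen stabilise a benzylic cation.

Step 6
Reactants: 6 methyl (2S)-3-[(tert-butyldiphenylsilyl)oxy]-2-(4-formyl-2-hydroxy-6-methoxyphenoxy)propanoate
Product: 9 methyl (2S)-3-[(tert-butyldiphenylsilyl)oxy]-2-[4-(1,3-dioxolan-2-yl)-2-hydroxy-6-methoxyphenoxy]propanoate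
Conditions: TMSOCH2CH2OTMS, TMSOTf (cat.), CH2Cl2, −78 → −20 °C; pyridine; aq. NaHCO3/MeOH
Reagents that add atoms: 1,2-bis(trimethylsilyloxy)ethane, C[Si](C)(C)OCCO[Si](C)(C)C
Why: Noyori acetalisation of an aromatic aldehyde; the low temperature and aprotic medium keep the ester from lactonising onto the neighbouring phenol and leave C8' and the silyl ether alone, and the bicarbonate/methanol work-up frees the phenol from any trimethylsilyl ether.

Step 7
Reactants: 9 methyl (2S)-3-[(tert-butyldiphenylsilyl)oxy]-2-[4-(1,3-dioxolan-2-yl)-2-hydroxy-6-methoxyphenoxy]propanoate; 8 (4-bromo-2-methoxyphenoxy)tri(propan-2-yl)silane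
Product: 12 (1RS,2S)-3-[(tert-butyldiphenylsilyl)oxy]-2-[4-(1,3-dioxolan-2-yl)-2-hydroxy-6-methoxyphenoxy]-1-{3-methoxy-4-[(triisopropylsilyl)oxy]phenyl}propan-1-ol (both C7' epimers), via aryl Grignard reagent 10 (not isolated), via α-aryloxy aldehyde 11 (not isolated)
Conditions: 8, Mg, THF, 50 °C (to 10); 9, iBu2AlH (2.1 equiv), CH2Cl2, −78 °C; then 10 (4 equiv), −78 → 0 °C; aq. KNaC4H4O6
Reagents that add atoms: none
Why: One-pot partial reduction of an α-alkoxy ester followed by Grignard addition: the first equivalent of hydride is consumed by the phenol, the second gives an aluminium hemiacetal that is stable at −78 °C and releases aldehyde 11 only on warming in the presence of excess 10, so the epimerisable aldehyde is never handled. No facial selectivity is asked of the addition, because both C7' epimers of 12 serve in step 8.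

Step 8
Reactants: 12 (1RS,2S)-3-[(tert-butyldiphenylsilyl)oxy]-2-[4-(1,3-dioxolan-2-yl)-2-hydroxy-6-methoxyphenoxy]-1-{3-methoxy-4-[(triisopropylsilyl)oxy]phenyl}propan-1-ol
Product: 14 (2S,3S)-3-{[(tert-butyldiphenylsilyl)oxy]methyl}-7-(1,3-dioxolan-2-yl)-5-methoxy-2-{3-methoxy-4-[(triisopropylsilyl)oxy]phenyl}-2,3-dihydro-1,4-benzodioxine (trans; 7'S,8'S), via cis-benzodioxane 13 (not isolated)
Conditions: camphorsulfonic acid (0.1–0.2 equiv), 4 Å MS, CH2Cl2, 0 °C → rt
Reagents that add atoms: none
Why: The acid protonates the C7' hydroxyl of either epimer of 12, and loss of water gives one and the same planar benzylic cation, stabilised as an oxocarbenium (quinone-methide-like) ion by the para silyloxy oxygen of ring C; the ring A phenol O3 adds to C7' and closes ring B in a 6-exo-trig mode, forming the O3–C7' bond. The closest known reaction type is the acid-mediated dehydrative cyclisation of 1-aryl-2-(2-hydroxyaryloxy)propane-1,3-diols to 2-aryl-1,4-benzodioxanes, an intramolecular SN1 etherification. The benzylic aryl ether so formed can ionise again under the same acid, so the cis isomer 13 returns to the cation and the mixture should drain into the trans isomer 14, in which ring C and the C9' arm are both pseudo-equatorial on the half-chair dioxane. The new stereocentre C7' is thus controlled by the fixed C8' centre under thermodynamic control, and C8' itself has no ionisable bond under these conditions. The step needs ionisation at C7' in preference to damage at the dioxolane and the silyl ethers: the sieves take up the one equivalent of water set free, the dioxolane can only re-close in its absence, and any aldehyde 15 that does form is the product of the next step. It also needs trapping of the cation to be faster than loss of the C8' proton to an enol ether, which would endanger C8'; the intramolecular phenol, the catalytic amount of acid and the low temperature serve this.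

Step 9
Reactants: 14 (2S,3S)-3-{[(tert-butyldiphenylsilyl)oxy]methyl}-7-(1,3-dioxolan-2-yl)-5-methoxy-2-{3-methoxy-4-[(triisopropylsilyl)oxy]phenyl}-2,3-dihydro-1,4-benzodioxine
Product: 15 (2S,3S)-2-{[(tert-butyldiphenylsilyl)oxy]methyl}-8-methoxy-3-{3-methoxy-4-[(triisopropylsilyl)oxy]phenyl}-2,3-dihydro-1,4-benzodioxine-6-carbaldehyde
Conditions: PPTS, acetone/H2O (10:1), 40 °C
Reagents that add atoms: water, O
Why: Acid-catalysed hydrolysis of an aryl dioxolane under buffered conditions; the acetal should hydrolyse far faster than the benzylic aryl ether can ionise, and the TBDPS and aryl TIPS ethers tolerate pyridinium tosylate in wet acetone.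

Step 10
Reactants: 15 (2S,3S)-2-{[(tert-butyldiphenylsilyl)oxy]methyl}-8-methoxy-3-{3-methoxy-4-[(triisopropylsilyl)oxy]phenyl}-2,3-dihydro-1,4-benzodioxine-6-carbaldehyde
Product: 16 (2E)-3-[(2S,3S)-2-{[(tert-butyldiphenylsilyl)oxy]methyl}-8-methoxy-3-{3-methoxy-4-[(triisopropylsilyl)oxy]phenyl}-2,3-dihydro-1,4-benzodioxin-6-yl]prop-2-enal
Conditions: Ph3P=CHCHO (1.3 equiv), toluene, 80 °C
Reagents that add atoms: (triphenylphosphoranylidene)acetaldehyde, O=CC=P(c1ccccc1)(c1ccccc1)c1ccccc1
Why: Wittig olefination with a stabilised formyl ylide, which should give the (E)-enal; the neutral conditions leave both stereocentres and both silyl ethers untouched, and a small excess of ylide with early work-up limits a second homologation.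

Step 11
Reactants: 16 (2E)-3-[(2S,3S)-2-{[(tert-butyldiphenylsilyl)oxy]methyl}-8-methoxy-3-{3-methoxy-4-[(triisopropylsilyl)oxy]phenyl}-2,3-dihydro-1,4-benzodioxin-6-yl]prop-2-enal
Product: 17 (2E)-3-[(2S,3S)-3-(4-hydroxy-3-methoxyphenyl)-2-(hydroxymethyl)-8-methoxy-2,3-dihydro-1,4-benzodioxin-6-yl]prop-2-enal, (7'S,8'S)-nocomtal
Conditions: Bu4NF, AcOH, THF, 0 °C → rt
Reagents that add atoms: none
Why: Fluoride-mediated cleavage of the aryl triisopropylsilyl and the primary tert-butyldiphenylsilyl ether in one operation; acetic acid buffers the phenoxide so that the enal and the benzylic aryl ether are not exposed to strong base, and no stereocentre takes part.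

## Compound list

1 | methyl (4R)-2,2-dimethyl-1,3-dioxolane-4-carboxylate | COC(=O)[C@H]1COC(C)(C)O1 | starting material
2 | methyl (2R)-2,3-dihydroxypropanoate | COC(=O)[C@H](O)CO | intermediate
3 | methyl (2R)-3-[(tert-butyldiphenylsilyl)oxy]-2-hydroxypropanoate | COC(=O)[C@H](O)CO[Si](c1ccccc1)(c1ccccc1)C(C)(C)C | intermediate
4 | methyl (2R)-3-[(tert-butyldiphenylsilyl)oxy]-2-[(trifluoromethanesulfonyl)oxy]propanoate | COC(=O)[C@H](OS(=O)(=O)C(F)(F)F)CO[Si](c1ccccc1)(c1ccccc1)C(C)(C)C | intermediate
5 | 3,4-dihydroxy-5-methoxybenzaldehyde (5-hydroxyvanillin) | COc1cc(C=O)cc(O)c1O | starting material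
6 | methyl (2S)-3-[(tert-butyldiphenylsilyl)oxy]-2-(4-formyl-2-hydroxy-6-methoxyphenoxy)propanoate | COC(=O)[C@@H](Oc1c(O)cc(C=O)cc1OC)CO[Si](c1ccccc1)(c1ccccc1)C(C)(C)C | intermediate
7 | 4-bromo-2-methoxyphenol | COc1cc(Br)ccc1O | starting material
8 | (4-bromo-2-methoxyphenoxy)tri(propan-2-yl)silane | COc1cc(Br)ccc1O[Si](C(C)C)(C(C)C)C(C)C | intermediate
9 | methyl (2S)-3-[(tert-butyldiphenylsilyl)oxy]-2-[4-(1,3-dioxolan-2-yl)-2-hydroxy-6-methoxyphenoxy]propanoate | COC(=O)[C@@H](Oc1c(O)cc(C2OCCO2)cc1OC)CO[Si](c1ccccc1)(c1ccccc1)C(C)(C)C | intermediate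
10 | {3-methoxy-4-[(triisopropylsilyl)oxy]phenyl}magnesium bromide | COc1cc([Mg]Br)ccc1O[Si](C(C)C)(C(C)C)C(C)C | intermediate
11 | (2S)-3-[(tert-butyldiphenylsilyl)oxy]-2-[4-(1,3-dioxolan-2-yl)-2-hydroxy-6-methoxyphenoxy]propanal | O=C[C@@H](Oc1c(O)cc(C2OCCO2)cc1OC)CO[Si](c1ccccc1)(c1ccccc1)C(C)(C)C | intermediate
12 | (1RS,2S)-3-[(tert-butyldiphenylsilyl)oxy]-2-[4-(1,3-dioxolan-2-yl)-2-hydroxy-6-methoxyphenoxy]-1-{3-methoxy-4-[(triisopropylsilyl)oxy]phenyl}propan-1-ol | COc1cc(ccc1O[Si](C(C)C)(C(C)C)C(C)C)C(O)[C@@H](Oc1c(O)cc(C2OCCO2)cc1OC)CO[Si](c1ccccc1)(c1ccccc1)C(C)(C)C | intermediate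
13 | (2R,3S)-3-{[(tert-butyldiphenylsilyl)oxy]methyl}-7-(1,3-dioxolan-2-yl)-5-methoxy-2-{3-methoxy-4-[(triisopropylsilyl)oxy]phenyl}-2,3-dihydro-1,4-benzodioxine (cis; 7'R,8'S) | COc1cc([C@H]2Oc3cc(C4OCCO4)cc(OC)c3O[C@H]2CO[Si](c2ccccc2)(c2ccccc2)C(C)(C)C)ccc1O[Si](C(C)C)(C(C)C)C(C)C | intermediate
14 | (2S,3S)-3-{[(tert-butyldiphenylsilyl)oxy]methyl}-7-(1,3-dioxolan-2-yl)-5-methoxy-2-{3-methoxy-4-[(triisopropylsilyl)oxy]phenyl}-2,3-dihydro-1,4-benzodioxine (trans; 7'S,8'S) | COc1cc([C@@H]2Oc3cc(C4OCCO4)cc(OC)c3O[C@H]2CO[Si](c2ccccc2)(c2ccccc2)C(C)(C)C)ccc1O[Si](C(C)C)(C(C)C)C(C)C | intermediate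
15 | (2S,3S)-2-{[(tert-butyldiphenylsilyl)oxy]methyl}-8-methoxy-3-{3-methoxy-4-[(triisopropylsilyl)oxy]phenyl}-2,3-dihydro-1,4-benzodioxine-6-carbaldehyde | COc1cc([C@@H]2Oc3cc(C=O)cc(OC)c3O[C@H]2CO[Si](c2ccccc2)(c2ccccc2)C(C)(C)C)ccc1O[Si](C(C)C)(C(C)C)C(C)C | intermediate
16 | (2E)-3-[(2S,3S)-2-{[(tert-butyldiphenylsilyl)oxy]methyl}-8-methoxy-3-{3-methoxy-4-[(triisopropylsilyl)oxy]phenyl}-2,3-dihydro-1,4-benzodioxin-6-yl]prop-2-enal | COc1cc([C@@H]2Oc3cc(/C=C/C=O)cc(OC)c3O[C@H]2CO[Si](c2ccccc2)(c2ccccc2)C(C)(C)C)ccc1O[Si](C(C)C)(C(C)C)C(C)C | intermediate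
17 | (2E)-3-[(2S,3S)-3-(4-hydroxy-3-methoxyphenyl)-2-(hydroxymethyl)-8-methoxy-2,3-dihydro-1,4-benzodioxin-6-yl]prop-2-enal, (7'S,8'S)-nocomtal | COc1cc([C@@H]2Oc3cc(/C=C/C=O)cc(OC)c3O[C@H]2CO)ccc1O | target

## Step count and risks

Total: 11 steps. Longest linear sequence: 10 steps (steps 1–4 and 6–11, from 1 to 17); step 5 is the side branch that supplies ring C.

**Step 8 (key step).** The most likely failure is incomplete equilibration. Re-ionisation of the para-silyloxybenzyl aryl ether may be slow with catalytic sulfonic acid, so the kinetic cis/trans mixture would persist. A second risk is loss of the C8' proton from the cation, which would erode the C8' configuration if the acid is made stronger or the mixture is heated to force equilibration. The fallback sets out from the mixture of 13 and 14 and moves the equilibration to the quinone methide manifold. One equivalent of Bu4NF in THF at 0 °C removes the aryl silyl group ahead of the primary TBDPS ether and gives the cis phenol 4-[(2R,3S)-3-{[(tert-butyldiphenylsilyl)oxy]methyl}-7-(1,3-dioxolan-2-yl)-5-methoxy-2,3-dihydro-1,4-benzodioxin-2-yl]-2-methoxyphenol F1 together with its trans isomer 4-[(2S,3S)-3-{[(tert-butyldiphenylsilyl)oxy]methyl}-7-(1,3-dioxolan-2-yl)-5-methoxy-2,3-dihydro-1,4-benzodioxin-2-yl]-2-methoxyphenol F2. K2CO3 in DMF at 60 °C lets the phenoxide expel O3 as a para-quinone methide, which re-closes, so that F1 is converted into F2. Silylation of F2 with TIPSCl and imidazole returns to the route at 14.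

**Step 4.** Alkylation may occur at O3 or at both oxygens, and the product may lactonise onto the free O3 hydroxyl, because the selectivity rests only on the acidity difference of the two phenols. A lactone would still converge in step 7, but a wrong regiochemistry would not. The fallback sets out from 4 and uses a ring A partner with a single hydroxyl, 3-bromo-4-hydroxy-5-methoxybenzaldehyde (5-bromovanillin) F3. Its phenoxide displaces the triflate as in step 4 to give methyl (2S)-2-(2-bromo-4-formyl-6-methoxyphenoxy)-3-[(tert-butyldiphenylsilyl)oxy]propanoate F4. Acetalisation as in step 6 gives methyl (2S)-2-[2-bromo-4-(1,3-dioxolan-2-yl)-6-methoxyphenoxy]-3-[(tert-butyldiphenylsilyl)oxy]propanoate F5. Miyaura borylation (B2pin2, Pd(dppf)Cl2, KOAc, dioxane, 80 °C) gives methyl (2S)-3-[(tert-butyldiphenylsilyl)oxy]-2-[4-(1,3-dioxolan-2-yl)-2-methoxy-6-(4,4,5,5-tetramethyl-1,3,2-dioxaborolan-2-yl)phenoxy]propanoate F6. Oxidation of the boronate with NaBO3·4H2O in THF/H2O installs the O3 hydroxyl and returns to the route at 9.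

**Step 7.** Over-reduction of the ester to the primary alcohol and epimerisation or β-elimination at C8' may occur once the aldehyde is released, because the hydride stoichiometry is blurred by the free phenol. The fallback sets out from 9 and separates the two events. Reduction with iBu2AlH at −78 °C and work-up lets the aldehyde close onto the O3 hydroxyl to give the cyclic hemiacetal (3S)-3-{[(tert-butyldiphenylsilyl)oxy]methyl}-7-(1,3-dioxolan-2-yl)-5-methoxy-2,3-dihydro-1,4-benzodioxin-2-ol F7. In this form C8' is no longer next to a free carbonyl group and the compound can be purified. Addition of excess 10 to this lactol opens it and returns to the route at 12.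

**Step 10.** A second Wittig homologation of the product enal to a dienal may compete with slow conversion of the electron-rich aldehyde. The fallback sets out from 15. A Horner–Wadsworth–Emmons reaction with triethyl phosphonoacetate and NaH gives ethyl (2E)-3-[(2S,3S)-2-{[(tert-butyldiphenylsilyl)oxy]methyl}-8-methoxy-3-{3-methoxy-4-[(triisopropylsilyl)oxy]phenyl}-2,3-dihydro-1,4-benzodioxin-6-yl]prop-2-enoate F8. Reduction with iBu2AlH gives the allylic alcohol (2E)-3-[(2S,3S)-2-{[(tert-butyldiphenylsilyl)oxy]methyl}-8-methoxy-3-{3-methoxy-4-[(triisopropylsilyl)oxy]phenyl}-2,3-dihydro-1,4-benzodioxin-6-yl]prop-2-en-1-ol F9. Oxidation with MnO2 returns to the route at 16.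

**Step 11.** Basic fluoride may open ring B through the phenoxide (quinone methide formation) or degrade the enal by conjugate addition and condensation. The fallback sets out from 15 and changes the order of events. Desilylation with Bu4NF and AcOH at the aldehyde stage gives (2S,3S)-3-(4-hydroxy-3-methoxyphenyl)-2-(hydroxymethyl)-8-methoxy-2,3-dihydro-1,4-benzodioxine-6-carbaldehyde F10. The Wittig reaction with Ph3P=CHCHO is then run last on this unprotected aldehyde and returns to the route at 17, so the enal never meets fluoride.

## Further compounds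

F1 | step 8 | 4-[(2R,3S)-3-{[(tert-butyldiphenylsilyl)oxy]methyl}-7-(1,3-dioxolan-2-yl)-5-methoxy-2,3-dihydro-1,4-benzodioxin-2-yl]-2-methoxyphenol | COc1cc([C@H]2Oc3cc(C4OCCO4)cc(OC)c3O[C@H]2CO[Si](c2ccccc2)(c2ccccc2)C(C)(C)C)ccc1O
F2 | step 8 | 4-[(2S,3S)-3-{[(tert-butyldiphenylsilyl)oxy]methyl}-7-(1,3-dioxolan-2-yl)-5-methoxy-2,3-dihydro-1,4-benzodioxin-2-yl]-2-methoxyphenol | COc1cc([C@@H]2Oc3cc(C4OCCO4)cc(OC)c3O[C@H]2CO[Si](c2ccccc2)(c2ccccc2)C(C)(C)C)ccc1O
F3 | step 4 | 3-bromo-4-hydroxy-5-methoxybenzaldehyde (5-bromovanillin) | COc1cc(C=O)cc(Br)c1O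
F4 | step 4 | methyl (2S)-2-(2-bromo-4-formyl-6-methoxyphenoxy)-3-[(tert-butyldiphenylsilyl)oxy]propanoate | COC(=O)[C@@H](Oc1c(Br)cc(C=O)cc1OC)CO[Si](c1ccccc1)(c1ccccc1)C(C)(C)C
F5 | step 4 | methyl (2S)-2-[2-bromo-4-(1,3-dioxolan-2-yl)-6-methoxyphenoxy]-3-[(tert-butyldiphenylsilyl)oxy]propanoate | COC(=O)[C@@H](Oc1c(Br)cc(C2OCCO2)cc1OC)CO[Si](c1ccccc1)(c1ccccc1)C(C)(C)C
F6 | step 4 | methyl (2S)-3-[(tert-butyldiphenylsilyl)oxy]-2-[4-(1,3-dioxolan-2-yl)-2-methoxy-6-(4,4,5,5-tetramethyl-1,3,2-dioxaborolan-2-yl)phenoxy]propanoate | COC(=O)[C@@H](Oc1c(B2OC(C)(C)C(C)(C)O2)cc(C3OCCO3)cc1OC)CO[Si](c1ccccc1)(c1ccccc1)C(C)(C)C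
F7 | step 7 | (3S)-3-{[(tert-butyldiphenylsilyl)oxy]methyl}-7-(1,3-dioxolan-2-yl)-5-methoxy-2,3-dihydro-1,4-benzodioxin-2-ol | OC1Oc2cc(C3OCCO3)cc(OC)c2O[C@H]1CO[Si](c1ccccc1)(c1ccccc1)C(C)(C)C
F8 | step 10 | ethyl (2E)-3-[(2S,3S)-2-{[(tert-butyldiphenylsilyl)oxy]methyl}-8-methoxy-3-{3-methoxy-4-[(triisopropylsilyl)oxy]phenyl}-2,3-dihydro-1,4-benzodioxin-6-yl]prop-2-enoate | COc1cc([C@@H]2Oc3cc(/C=C/C(=O)OCC)cc(OC)c3O[C@H]2CO[Si](c2ccccc2)(c2ccccc2)C(C)(C)C)ccc1O[Si](C(C)C)(C(C)C)C(C)C
F9 | step 10 | (2E)-3-[(2S,3S)-2-{[(tert-butyldiphenylsilyl)oxy]methyl}-8-methoxy-3-{3-methoxy-4-[(triisopropylsilyl)oxy]phenyl}-2,3-dihydro-1,4-benzodioxin-6-yl]prop-2-en-1-ol | COc1cc([C@@H]2Oc3cc(/C=C/CO)cc(OC)c3O[C@H]2CO[Si](c2ccccc2)(c2ccccc2)C(C)(C)C)ccc1O[Si](C(C)C)(C(C)C)C(C)C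
F10 | step 11 | (2S,3S)-3-(4-hydroxy-3-methoxyphenyl)-2-(hydroxymethyl)-8-methoxy-2,3-dihydro-1,4-benzodioxine-6-carbaldehyde | COc1cc([C@@H]2Oc3cc(C=O)cc(OC)c3O[C@H]2CO)ccc1O
A1 | alternative 1 | 4-hydroxy-3-methoxy-5-({(1R)-1-[3-methoxy-4-(triisopropylsilyloxy)phenyl]prop-2-en-1-yl}oxy)benzaldehyde | COc1cc([C@@H](C=C)Oc2cc(C=O)cc(OC)c2O)ccc1O[Si](C(C)C)(C(C)C)C(C)C
A2 | alternative 1 | trans-2-(iodomethyl)-8-methoxy-3-[3-methoxy-4-(triisopropylsilyloxy)phenyl]-2,3-dihydro-1,4-benzodioxine-6-carbaldehyde (ring C and CH2I placed as ring C and CH2OH in the target) | COc1cc([C@@H]2Oc3cc(C=O)cc(OC)c3O[C@H]2CI)ccc1O[Si](C(C)C)(C(C)C)C(C)C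
A3 | alternative 2 | methyl 2-[4-(benzyloxy)-3-methoxyphenyl]-7-methoxy-1,3-benzodioxole-5-carboxylate (racemic) | COc1cc(C2Oc3cc(C(=O)OC)cc(OC)c3O2)ccc1OCc1ccccc1
A4 | alternative 2 | 2-ethyl 6-methyl trans-3-[4-(benzyloxy)-3-methoxyphenyl]-8-methoxy-2,3-dihydro-1,4-benzodioxine-2,6-dicarboxylate (C7' and C8' placed as in the target) | COc1cc([C@@H]2Oc3cc(C(=O)OC)cc(OC)c3O[C@H]2C(=O)OCC)ccc1OCc1ccccc1
A5 | alternative 3 | methyl 3-{(1S,2S)-1-[4-(benzyloxy)-3-methoxyphenyl]-3-[(tert-butyldimethylsilyl)oxy]-2-hydroxypropoxy}-4-bromo-5-methoxybenzoate | COc1cc([C@H](Oc2cc(C(=O)OC)cc(OC)c2Br)[C@@H](O)CO[Si](C)(C)C(C)(C)C)ccc1OCc1ccccc1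
A6 | alternative 3 | methyl (2S,3S)-3-[4-(benzyloxy)-3-methoxyphenyl]-2-{[(tert-butyldimethylsilyl)oxy]methyl}-8-methoxy-2,3-dihydro-1,4-benzodioxine-6-carboxylate | COc1cc([C@@H]2Oc3cc(C(=O)OC)cc(OC)c3O[C@H]2CO[Si](C)(C)C(C)(C)C)ccc1OCc1ccccc1
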